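The route rests on cutting the bridged δ-lactone from the decalin at two bonds: C4–C5 (methyl-bearing quaternary carbon to the ring-fusion CH) and C10–C20 (angular carbon to the lactone OCH2). The precursor is an enantiopure 4-silyloxycyclohexenone (ring B) whose enone C5=C10–C9=O carries at C10 a three-carbon chain ending in a chloromethyl 2-methylalkanoate. One base-mediated Michael addition/enolate alkylation cascade, an anionic formal [4+2], joins the ester enolate carbon C4 to C5 and the resulting enolate carbon C10 to C20. It exploits the lactone ring C10–C20–O–C19–C4–C5, which shares C4, C5 and C10 with ring A: both rings close as a 3-oxabicyclo[3.3.1]nonanone and three stereocentres are set.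

Key step: step 8

Remark (numbering): labdane numbering is used. C1–C3 are the CH2 groups of ring A; C4 carries the methyl group (C18) and the lactone carbonyl (C19); C5 is the ring-fusion CH; C6 carries the acetate; C7 is CH2; C8 is the spiro-epoxide carbon (C17 its CH2); C9 is the spiro carbon next to C10; C10 is the angular carbon; C20 is the lactone OCH2; C11/C12 are the CH2CH2 of the tetrahydrofuran; C13 is the second spiro carbon; C14=C15 is the enol ether; C16 is the dihydrofuran OCH2. α is the face of H-5, β the face of C20.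

Remark (assumption): ester 6 is used racemic, because its α-carbon (the future C4) is enolised in step 8; compounds 7–10 are therefore epimer pairs at that carbon.

Step 1
Reactants: 1 1,4-dioxaspiro[4.5]dec-6-en-8-one
Product: 2 (S)-1,4-dioxaspiro[4.5]dec-6-en-8-ol
Conditions: (R)-Me-CBS (10 mol%), BH3·SMe2, THF, −30 °C; MeOH quench
Reagents that add atoms: none
Why: Corey–Bakshi–Shibata reduction, in which the alkenyl flank acts as the large group, so the (R)-oxazaborolidine should give the (S)-allylic alcohol, the carbinol that later steers the key step.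

Step 2
Reactants: 2 (S)-1,4-dioxaspiro[4.5]dec-6-en-8-ol
Product: 3 (S)-8-(tert-butyldimethylsilyloxy)-1,4-dioxaspiro[4.5]dec-6-ene
Conditions: TBSCl, imidazole, DMF, rt
Reagents that add atoms: tert-butyldimethylsilyl chloride, CC(C)(C)[Si](C)(C)Cl
Why: Standard silylation of a secondary allylic alcohol, which leaves the stereocentre untouched and installs the bulky group that will shield one enone face.

Step 3
Reactants: 3 (S)-8-(tert-butyldimethylsilyloxy)-1,4-dioxaspiro[4.5]dec-6-ene
Product: 4 (S)-4-(tert-butyldimethylsilyloxy)cyclohex-2-en-1-one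
Conditions: PPTS, acetone/H2O, rt
Reagents that add atoms: water, O
Why: Mild acid-catalysed ketal hydrolysis unmasks the ketone in conjugation with the alkene, so the silyloxy carbon becomes C4 of the enone (future C6) without change at the stereocentre.

Step 4
Reactants: 4 (S)-4-(tert-butyldimethylsilyloxy)cyclohex-2-en-1-one
Product: 5 (S)-4-(tert-butyldimethylsilyloxy)-2-iodocyclohex-2-en-1-one
Conditions: I2, pyridine, CH2Cl2, 0 °C → rt
Reagents that add atoms: iodine, II
Why: α-Iodination of an enone by pyridine conjugate addition, iodination of the enolate and elimination, which is well established for 4-substituted cyclohexenones.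

Step 5
Reactants: 5 (S)-4-(tert-butyldimethylsilyloxy)-2-iodocyclohex-2-en-1-one; 6 ethyl 2-methylpent-4-enoate
Product: 8 ethyl 5-[(3S)-3-(tert-butyldimethylsilyloxy)-6-oxocyclohex-1-en-1-yl]-2-methylpentanoate, via alkylborane 7 (not isolated)
Conditions: 6, 9-BBN, THF, rt; then 5, PdCl2(dppf), Ph3As, Cs2CO3, DMF/H2O, rt
Reagents that add atoms: none
Why: Anti-Markovnikov hydroboration of the terminal alkene and B-alkyl Suzuki–Miyaura coupling with the α-iodoenone join C1 to C10 under conditions that tolerate the ester and the silyl ether.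

Step 6
Reactants: 8 ethyl 5-[(3S)-3-(tert-butyldimethylsilyloxy)-6-oxocyclohex-1-en-1-yl]-2-methylpentanoate
Product: 9 5-[(3S)-3-(tert-butyldimethylsilyloxy)-6-oxocyclohex-1-en-1-yl]-2-methylpentanoic acid
Conditions: LiOH·H2O, THF/H2O, rt; then 1 M HCl
Reagents that add atoms: lithium hydroxide, [Li+].[OH-]
Why: Saponification of an unhindered ethyl ester; the γ-silyloxy enone has no β-leaving group and should survive aqueous hydroxide at room temperature.

Step 7
Reactants: 9 5-[(3S)-3-(tert-butyldimethylsilyloxy)-6-oxocyclohex-1-en-1-yl]-2-methylpentanoic acid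
Product: 10 chloromethyl 5-[(3S)-3-(tert-butyldimethylsilyloxy)-6-oxocyclohex-1-en-1-yl]-2-methylpentanoate
Conditions: ClCH2OSO2Cl, NaHCO3, Bu4NHSO4, CH2Cl2/H2O, rt
Reagents that add atoms: chloromethyl chlorosulfate, ClCOS(=O)(=O)Cl
Why: Phase-transfer O-alkylation of the carboxylate, in which chlorosulfate is displaced in preference to chloride, is the standard way to make chloromethyl esters and places C20 on the ester oxygen.

Step 8
Reactants: 10 chloromethyl 5-[(3S)-3-(tert-butyldimethylsilyloxy)-6-oxocyclohex-1-en-1-yl]-2-methylpentanoate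
Product: 12 tricyclic keto lactone (6α-OTBS; 9-oxo; 19,20-olide; A/B trans), via potassium enolate 11 (not isolated)
Conditions: KHMDS (1.1 equiv), THF (5 mM), −78 → 0 °C
Reagents that add atoms: none
Why: KHMDS generates the potassium enolate of the chloromethyl ester (C4), which adds intramolecularly to C5 of the enone (6-endo-trig Michael closure of ring A) to give ketone enolate 11; its C10 then displaces chloride from the acyloxymethyl carbon C20 (6-(enolexo)-exo-tet closure of the lactone ring), so that C4–C5 and C10–C20 form in one anionic formal [4+2] annulation. The closest known reaction types are Michael-initiated ring closure and the Michael/alkylation α,α′-annulations that give bicyclo[3.3.1]nonanones, and C-alkylation of enolates by chloromethyl esters is standard. C5 is controlled by the C6 silyloxy group (attack anti to it, as for cuprates on 4-silyloxycyclohexenones), C4 by the chair-like Michael transition state that keeps the methyl group equatorial and the bulky enolate carbon axial, away from the peri C6 substituent, and C10 by the tether, since C20 can reach C10 only from the face that carries the axial C19 ester, trans to H-5. The step needs reaction through the ester enolate although the ketone α′-position (C8) is deprotonated faster, 1,4- rather than 1,2-addition, and C- rather than O-alkylation. These are secured because HMDS-mediated proton exchange interconverts the enolates and only the ester enolate has an irreversible intramolecular outlet, the aldol addition to C9 is reversible, and O-alkylation would need an eight-membered ring. High dilution suppresses intermolecular alkylation, and a C4 epimer with an equatorial ester cannot lactonise and should return by retro-Michael reaction.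

Step 9
Reactants: 12 tricyclic keto lactone (6α-OTBS; 9-oxo; 19,20-olide)
Product: 13 enol triflate (C8=C9; 9-OTf; 6α-OTBS; 19,20-olide)
Conditions: KHMDS, PhNTf2, THF, −78 °C
Reagents that add atoms: N-phenylbis(trifluoromethanesulfonimide), O=S(=O)(N(c1ccccc1)S(=O)(=O)C(F)(F)F)C(F)(F)F
Why: C8 is the only enolisable position of the ketone (C10 and the lactone α-carbon C4 are quaternary), so deprotonation and O-triflation should give a single enol triflate.

Step 10
Reactants: 14 2,2-dimethyl-1,3-dioxan-5-one; 15 vinylmagnesium bromide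
Product: 16 2,2-dimethyl-5-vinyl-1,3-dioxan-5-ol
Conditions: THF, −78 → 0 °C; aq. NH4Cl
Reagents that add atoms: none
Why: Grignard 1,2-addition to a symmetrical ketone gives an achiral tertiary carbinol that holds C11–C13 and two identical CH2O arms (the future C14 and C16).

Step 11
Reactants: 13 enol triflate (C8=C9; 9-OTf; 6α-OTBS; 19,20-olide); 16 2,2-dimethyl-5-vinyl-1,3-dioxan-5-ol
Product: 18 Δ8-alkene with a 2-(5-hydroxy-2,2-dimethyl-1,3-dioxan-5-yl)ethyl chain at C9 (6α-OTBS; 19,20-olide), via alkylborane 17 (not isolated)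
Conditions: 16, 9-BBN (2.2 equiv), THF, rt; then 13, PdCl2(dppf), Ph3As, Cs2CO3, DMF/H2O, 40 °C
Reagents that add atoms: none
Why: Hydroboration of the vinyl group (the carbinol is borylated by the second equivalent and freed again in the aqueous medium) and B-alkyl Suzuki–Miyaura coupling with the enol triflate form C9–C11 without creating a stereocentre.

Step 12
Reactants: 18 Δ8-alkene with the hydroxy-dioxanyl-ethyl chain at C9
Product: 19 9α,13-spiro-tetrahydrofuran 8α-alcohol (C13 spiro to the 2,2-dimethyl-1,3-dioxane; 6α-OTBS; 19,20-olide)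
Conditions: Re2O7, 2,6-lutidine, CH2Cl2, 0 °C → rt
Reagents that add atoms: rhenium(VII) oxide, O=[Re](=O)(=O)O[Re](=O)(=O)=O
Why: Rhenium(VII)-mediated syn-oxidative cyclisation of a bishomoallylic tertiary alcohol, in which the perrhenate ester adds the carbinol oxygen to C9 and an oxo oxygen to C8 suprafacially from the α-face (the β-face is shielded by the C20 bridge), should set the 9α-ether and give the 8α-alcohol.

Step 13
Reactants: 19 9α,13-spiro-tetrahydrofuran 8α-alcohol
Product: 20 9α,13-spiro-tetrahydrofuran 8-ketone (C13 spiro to the 2,2-dimethyl-1,3-dioxane; 6α-OTBS; 19,20-olide)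
Conditions: Dess–Martin periodinane, NaHCO3, CH2Cl2, rt
Reagents that add atoms: none
Why: Dess–Martin oxidation of the only free (secondary) alcohol gives the C8 ketone needed both as a temporary anchor for one CH2OH arm and for the later epoxide.

Step 14
Reactants: 20 9α,13-spiro-tetrahydrofuran 8-ketone
Product: 21 bicyclic hemiketal (8β-OH; O16 bonded to C8 on the α-face; free C14H2OH; 6α-OTBS; 19,20-olide)
Conditions: AcOH/THF/H2O (3:1:1), 40 °C
Reagents that add atoms: none
Why: Acetal hydrolysis frees both CH2OH arms, and only the arm cis to C8 across the tetrahydrofuran can add to the α-alkoxy ketone to form a six-membered hemiketal (3,8-dioxabicyclo[3.2.1]octane), which should be the resting form and so differentiates the arms, i.e. defines C13.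

Step 15
Reactants: 21 bicyclic hemiketal with free C14H2OH
Product: 22 hemiketal aldehyde (C14 = CHO; 6α-OTBS; 19,20-olide)
Conditions: Dess–Martin periodinane (1.1 equiv), NaHCO3, CH2Cl2, 0 °C
Reagents that add atoms: none
Why: Dess–Martin oxidation takes the only free primary alcohol to the aldehyde, while the hemiketal hydroxyl has no carbinol hydrogen and the C16 oxygen is tied up, so the C13 configuration is fixed.

Step 16
Reactants: 22 hemiketal aldehyde
Product: 23 hemiketal alkyne (C14≡C15H on C13; 6α-OTBS; 19,20-olide)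
Conditions: dimethyl (1-diazo-2-oxopropyl)phosphonate, K2CO3, MeOH, 0 °C → rt
Reagents that add atoms: dimethyl (1-diazo-2-oxopropyl)phosphonate, COP(=O)(OC)C(=[N+]=[N-])C(C)=O
Why: Ohira–Bestmann (Seyferth–Gilbert) homologation of a non-enolisable aldehyde adds C15 as a terminal alkyne without touching the quaternary C13.

Step 17
Reactants: 23 hemiketal alkyne
Product: 24 spiro-dihydrofuran 8-ketone (9α,13:15,16-diepoxy-14-ene; 13R; 6α-OTBS; 19,20-olide)
Conditions: Mo(CO)6 (30 mol%), Et3N, Et2O, hν (350 nm), rt
Reagents that add atoms: none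
Why: Molybdenum-vinylidene cycloisomerisation of a homopropargylic alcohol (5-endo O–C15 bond formation) gives the 2,3-dihydrofuran under basic conditions; the hemiketal supplies the free C16–OH by ring–chain equilibrium and the C8 ketone is released.

Step 18
Reactants: 24 spiro-dihydrofuran 8-ketone
Product: 25 8β,17-epoxide (epoxide O on the β-face, C17 α; 6α-OTBS; spiro-dihydrofuran; 19,20-olide)
Conditions: Me3S(O)I, NaH, DMSO/THF, rt → 45 °C
Reagents that add atoms: trimethylsulfoxonium iodide, C[S+](C)(C)=O.[I-]
Why: Corey–Chaykovsky epoxidation with dimethylsulfoxonium methylide forms the betaine reversibly and so places the new C–C bond equatorial (α), the axial approach being blocked by the syn-axial C20 bridge, which puts the epoxide oxygen on the β-face.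

Step 19
Reactants: 25 8β,17-epoxide with 6α-OTBS
Product: 26 6α-alcohol (8β,17-epoxide; spiro-dihydrofuran; 19,20-olide)
Conditions: TBAF, THF, rt
Reagents that add atoms: none
Why: Fluoride desilylation under basic conditions spares the acid-sensitive enol ether, the epoxide and the hindered lactone.

Step 20
Reactants: 26 6α-alcohol
Product: 27 6-ketone (8β,17-epoxide; spiro-dihydrofuran; 19,20-olide)
Conditions: Dess–Martin periodinane, pyridine, CH2Cl2, 0 °C → rt
Reagents that add atoms: none
Why: Buffered Dess–Martin oxidation removes the C6 stereocentre, whose steering role is finished, without acid damage to the enol ether.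

Step 21
Reactants: 27 6-ketone
Product: 28 6β-alcohol (8β,17-epoxide; spiro-dihydrofuran; 19,20-olide)
Conditions: NaBH4, MeOH/CH2Cl2, −40 °C
Reagents that add atoms: none
Why: Borohydride reduction delivers hydride from the open α-face (the β-face is blocked by the syn-axial C20 bridge, C19 and the epoxide oxygen), so the axial 6β-alcohol should result; the lactone and epoxide are inert.

Step 22
Reactants: 28 6β-alcohol
Product: 29 target, 6β-acetoxy-8β,17:9α,13:15,16-triepoxylabd-14-en-19,20-olide (13R)
Conditions: Ac2O, DMAP, pyridine, rt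
Reagents that add atoms: acetic anhydride, CC(=O)OC(C)=O
Why: DMAP-catalysed acylation of the hindered axial alcohol under basic conditions keeps the enol ether and epoxide intact.

Compound list
1 | 1,4-dioxaspiro[4.5]dec-6-en-8-one | O=C1CCC2(OCCO2)C=C1 | starting material
2 | (S)-1,4-dioxaspiro[4.5]dec-6-en-8-ol | O[C@H]1CCC2(OCCO2)C=C1 | intermediate
3 | (S)-8-(tert-butyldimethylsilyloxy)-1,4-dioxaspiro[4.5]dec-6-ene | CC(C)(C)[Si](C)(C)O[C@H]1CCC2(OCCO2)C=C1 | intermediate
4 | (S)-4-(tert-butyldimethylsilyloxy)cyclohex-2-en-1-one | CC(C)(C)[Si](C)(C)O[C@H]1CCC(=O)C=C1 | intermediate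
5 | (S)-4-(tert-butyldimethylsilyloxy)-2-iodocyclohex-2-en-1-one | CC(C)(C)[Si](C)(C)O[C@H]1CCC(=O)C(I)=C1 | intermediate
6 | ethyl 2-methylpent-4-enoate (racemic) | C=CCC(C)C(=O)OCC | starting material
7 | ethyl 5-(9-borabicyclo[3.3.1]nonan-9-yl)-2-methylpentanoate | CCOC(=O)C(C)CCCB1C2CCCC1CCC2 | intermediate (not isolated)
8 | ethyl 5-[(3S)-3-(tert-butyldimethylsilyloxy)-6-oxocyclohex-1-en-1-yl]-2-methylpentanoate (epimer pair at the ester α-carbon) | CC(C)(C)[Si](C)(C)O[C@H]1CCC(=O)C(CCCC(C)C(=O)OCC)=C1 | intermediate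
9 | 5-[(3S)-3-(tert-butyldimethylsilyloxy)-6-oxocyclohex-1-en-1-yl]-2-methylpentanoic acid (epimer pair) | CC(C)(C)[Si](C)(C)O[C@H]1CCC(=O)C(CCCC(C)C(=O)O)=C1 | intermediate
10 | chloromethyl 5-[(3S)-3-(tert-butyldimethylsilyloxy)-6-oxocyclohex-1-en-1-yl]-2-methylpentanoate (epimer pair) | CC(C)(C)[Si](C)(C)O[C@H]1CCC(=O)C(CCCC(C)C(=O)OCCl)=C1 | intermediate
11 | potassium enolate of the Michael adduct (ring A closed; C9–O−, C9=C10; 4α-methyl, 4β-chloromethyl ester; 5α-H; 6α-OTBS) | CC(C)(C)[Si](C)(C)O[C@H]1CCC([O-])=C2CCC[C@](C)(C(=O)OCCl)[C@H]12.[K+] | intermediate (not isolated)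
12 | tricyclic keto lactone: 6α-(tert-butyldimethylsilyloxy)-9-oxo-11,12,13,14,15,16,17-heptanorlabdan-19,20-olide (A/B trans; 4α-methyl; C19(=O)–O–C20H2 bridge on the β-face from C4 to C10) | CC(C)(C)[Si](C)(C)O[C@H]1CCC(=O)[C@]23CCC[C@](C)(C(=O)OC2)[C@H]13 | intermediate
13 | enol triflate: 6α-(tert-butyldimethylsilyloxy)-9-(trifluoromethylsulfonyloxy)-11,12,13,14,15,16,17-heptanorlabd-8-en-19,20-olide | CC(C)(C)[Si](C)(C)O[C@H]1CC=C(OS(=O)(=O)C(F)(F)F)[C@]23CCC[C@](C)(C(=O)OC2)[C@H]13 | intermediate
14 | 2,2-dimethyl-1,3-dioxan-5-one | CC1(C)OCC(=O)CO1 | starting material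
15 | vinylmagnesium bromide | C=C[Mg]Br | starting material
16 | 2,2-dimethyl-5-vinyl-1,3-dioxan-5-ol | C=CC1(O)COC(C)(C)OC1 | intermediate
17 | 5-[2-(9-borabicyclo[3.3.1]nonan-9-yl)ethyl]-2,2-dimethyl-1,3-dioxan-5-yl 9-borabicyclo[3.3.1]nonan-9-yl ether (B-alkyl borane, carbinol O-borylated) | CC1(C)OCC(CCB2C3CCCC2CCC3)(OB2C3CCCC2CCC3)CO1 | intermediate (not isolated)
18 | Δ8-alkene: 6α-(tert-butyldimethylsilyloxy)-19,20-olide core with a 2-(5-hydroxy-2,2-dimethyl-1,3-dioxan-5-yl)ethyl chain (C11–C12–C13) at C9 | CC(C)(C)[Si](C)(C)O[C@H]1CC=C(CCC4(O)COC(C)(C)OC4)[C@]23CCC[C@](C)(C(=O)OC2)[C@H]13 | intermediate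
19 | 9α,13-epoxy spiro-tetrahydrofuran 8α-alcohol (ether O on the α-face of C9, C11 β; C13 spiro to the 2,2-dimethyl-1,3-dioxane; 6α-OTBS; 19,20-olide) | CC(C)(C)[Si](C)(C)O[C@H]1C[C@@H](O)[C@]2(CCC4(COC(C)(C)OC4)O2)[C@]23CCC[C@](C)(C(=O)OC2)[C@H]13 | intermediate
20 | 8-ketone of 19 (9α,13-epoxy; C13 spiro to the 2,2-dimethyl-1,3-dioxane; 6α-OTBS; 19,20-olide) | CC(C)(C)[Si](C)(C)O[C@H]1CC(=O)[C@]2(CCC4(COC(C)(C)OC4)O2)[C@]23CCC[C@](C)(C(=O)OC2)[C@H]13 | intermediate
21 | bicyclic hemiketal: 9α,13-epoxy; C16H2–O bonded to C8 on the α-face, 8β-OH; free C14H2OH on C13 (the C16 arm is cis to C8 across the tetrahydrofuran); 6α-OTBS; 19,20-olide | CC(C)(C)[Si](C)(C)O[C@H]1C[C@]5(O)[C@]2(CC[C@@](CO)(CO5)O2)[C@]23CCC[C@](C)(C(=O)OC2)[C@H]13 | intermediate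
22 | hemiketal aldehyde: as 21 with C14 as CHO | CC(C)(C)[Si](C)(C)O[C@H]1C[C@]5(O)[C@]2(CC[C@@](C=O)(CO5)O2)[C@]23CCC[C@](C)(C(=O)OC2)[C@H]13 | intermediate
23 | hemiketal alkyne: as 21 with an ethynyl group (C14≡C15H) on C13 | CC(C)(C)[Si](C)(C)O[C@H]1C[C@]5(O)[C@]2(CC[C@@](C#C)(CO5)O2)[C@]23CCC[C@](C)(C(=O)OC2)[C@H]13 | intermediate
24 | 6α-(tert-butyldimethylsilyloxy)-8-oxo-9α,13:15,16-diepoxy-17-norlabd-14-en-19,20-olide (13R) | CC(C)(C)[Si](C)(C)O[C@H]1CC(=O)[C@]2(CC[C@]3(C=COC3)O2)[C@]23CCC[C@](C)(C(=O)OC2)[C@H]13 | intermediate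
25 | 6α-(tert-butyldimethylsilyloxy)-8β,17:9α,13:15,16-triepoxylabd-14-en-19,20-olide (13R; epoxide O β, C17 α) | CC(C)(C)[Si](C)(C)O[C@H]1C[C@@]2(CO2)[C@]2(CC[C@]3(C=COC3)O2)[C@]23CCC[C@](C)(C(=O)OC2)[C@H]13 | intermediate
26 | 6α-hydroxy-8β,17:9α,13:15,16-triepoxylabd-14-en-19,20-olide (13R) | O[C@H]1C[C@@]2(CO2)[C@]2(CC[C@]3(C=COC3)O2)[C@]23CCC[C@](C)(C(=O)OC2)[C@H]13 | intermediate
27 | 6-oxo-8β,17:9α,13:15,16-triepoxylabd-14-en-19,20-olide (13R) | O=C1C[C@@]2(CO2)[C@]2(CC[C@]3(C=COC3)O2)[C@]23CCC[C@](C)(C(=O)OC2)[C@H]13 | intermediate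
28 | 6β-hydroxy-8β,17:9α,13:15,16-triepoxylabd-14-en-19,20-olide (13R) | O[C@@H]1C[C@@]2(CO2)[C@]2(CC[C@]3(C=COC3)O2)[C@]23CCC[C@](C)(C(=O)OC2)[C@H]13 | intermediate
29 | 6β-acetoxy-8β,17:9α,13:15,16-triepoxylabd-14-en-19,20-olide (13R), CNP0173713.2 | CC(=O)O[C@@H]1C[C@@]2(CO2)[C@]2(CC[C@]3(C=COC3)O2)[C@]23CCC[C@](C)(C(=O)OC2)[C@H]13 | target

Total step count: 22. Longest linear sequence: 21 steps (1 → 29 through steps 1–9 and 11–22; step 10 makes the side-chain fragment).

Steps most likely to fail

Step 8. The base may deprotonate the ketone α′-position (C8) faster than the ester, and if proton exchange to the ester enolate is slow, intermolecular alkylation or oligomerisation can take over; a poor C4 preference in the Michael step would stall the cascade after the first ring. The fallback separates the two bond formations and makes C20 from formaldehyde. It sets out from 8: catalytic KOtBu in tBuOH/THF (protic, equilibrating conditions under which α′-enolisation is harmless) should give the ring-A-closed Michael adduct, the bicyclic keto ester F1. Its more substituted potassium enolate (KH, THF) is then treated with monomeric formaldehyde; aldol addition at C10 gives the 10β-hydroxymethyl ketone F2, whose alkoxide lactonises onto the axial C4 ester with loss of ethoxide, while an α-face aldolate can revert by retro-aldol. The route is rejoined at 12.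

Step 15. The oxidation relies on the cis CH2OH arm being masked as the hemiketal; if ring–chain equilibrium leaves much open keto diol, both arms are oxidised and the group selectivity that defines C13 is lost. The fallback locks the masked arm covalently. It sets out from 21: CSA in methanol should convert the hemiketal into the bicyclic methyl ketal F3; Dess–Martin oxidation then gives the ketal aldehyde F4 and Ohira–Bestmann homologation the ketal alkyne F5; PPTS in acetone/water hydrolyses the mixed ketal and the route is rejoined at 23.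

Step 12. The syn-oxidative cyclisation may be slow at the hindered trisubstituted alkene next to the quaternary C10, and perrhenic acid may cause dehydration of the tertiary alcohol or loss of the acetonide. The fallback replaces the metal-oxo syn addition by an electrophile-induced anti cyclisation. It sets out from 18: Hg(OCOCF3)2 in CH2Cl2, then aqueous NaCl, should give by reversible mercurinium formation and trans-diaxial opening (Hg axial β at C8, carbinol oxygen axial α at C9) the 8β-chloromercurio spiro ether F6; oxidative demercuration (NaBH4, O2, DMF) gives the 8-hydroxy spiro ether F7 as either C8 epimer, and Dess–Martin oxidation rejoins the route at 20.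

Further compounds
F1 | step 8 | Michael adduct, bicyclic keto ester (ring A closed; 4α-methyl, 4β-CO2Et; 5α-H, 10β-H; 6α-OTBS; 9-oxo) | CC(C)(C)[Si](C)(C)O[C@H]1CCC(=O)[C@H]2CCC[C@](C)(C(=O)OCC)[C@H]12
F2 | step 8 | 10β-hydroxymethyl ketone (aldol adduct of F1 with formaldehyde; 4β-CO2Et; 6α-OTBS) | CC(C)(C)[Si](C)(C)O[C@H]1CCC(=O)[C@@]2(CO)CCC[C@](C)(C(=O)OCC)[C@H]12
F3 | step 15 | bicyclic methyl ketal of 21 (8β-OMe; O16 on C8 α; free C14H2OH) | CC(C)(C)[Si](C)(C)O[C@H]1C[C@]5(OC)[C@]2(CC[C@@](CO)(CO5)O2)[C@]23CCC[C@](C)(C(=O)OC2)[C@H]13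
F4 | step 15 | ketal aldehyde (F3 with C14 as CHO) | CC(C)(C)[Si](C)(C)O[C@H]1C[C@]5(OC)[C@]2(CC[C@@](C=O)(CO5)O2)[C@]23CCC[C@](C)(C(=O)OC2)[C@H]13
F5 | step 15 | ketal alkyne (F3 with ethynyl on C13) | CC(C)(C)[Si](C)(C)O[C@H]1C[C@]5(OC)[C@]2(CC[C@@](C#C)(CO5)O2)[C@]23CCC[C@](C)(C(=O)OC2)[C@H]13
F6 | step 12 | 8β-chloromercurio 9α,13-spiro ether (C13 spiro to the 2,2-dimethyl-1,3-dioxane; 6α-OTBS) | CC(C)(C)[Si](C)(C)O[C@H]1C[C@H]([Hg]Cl)[C@]2(CCC4(COC(C)(C)OC4)O2)[C@]23CCC[C@](C)(C(=O)OC2)[C@H]13
F7 | step 12 | 8-hydroxy 9α,13-spiro ether (both C8 epimers) | CC(C)(C)[Si](C)(C)O[C@H]1CC(O)[C@]2(CCC4(COC(C)(C)OC4)O2)[C@]23CCC[C@](C)(C(=O)OC2)[C@H]13
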